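**Target 19:** [(1S,2R,3S,6S)-2,3-diacetoxy-1,6-dihydroxycyclohex-4-en-1-yl]methyl benzoate. Numbering used throughout: C1 is the quaternary carbinol carbon, C2 and C3 carry the acetates, C4=C5 is the alkene, C6 is the secondary carbinol, C7 is the exocyclic CH2; O1–O7 are the oxygens on these carbons.

## Structural features

The target is a single cyclohexene ring (C1–C6, double bond C4=C5) with one exocyclic carbon, C7, on C1 that carries the benzoate. Four adjacent ring carbons are oxygenated stereocentres, C6–C1–C2–C3: the tertiary carbinol C1 sits between the free allylic C6 hydroxyl and the C2 acetate, and the allylic C3 acetate follows C2. Read from the SMILES, O1, O2 and O6 lie on one face of the ring and O3 on the other, so C3 is the only centre that departs from an all-cis pattern. The fragile elements are the three esters placed next to two free hydroxyls (1,2- and 1,3-acyl shifts under base, O7→O6 and O2→O7 above all), the allylic C3 acetate and C6 alcohol (ionisation, allylic shift), and the tendency of such oxygenated cyclohexenes to lose water towards an arene. The carbon skeleton is trivial, since C1–C7 are the seven carbons of a benzoic acid; the real difficulty is to set the quaternary C1 relative to both neighbours in one absolute sense and to finish with five oxygens in four different states. The feature used is the plane through C7, C1 and C4: once C2/C3 and C5/C6 are both oxiranes cis to O1, this plane is a true mirror plane, the compound is meso, and every cis relationship of the target is already present. C4 of that meso compound carries one hydrogen syn to both oxiranes, and the key step removes it while one oxirane opens; this gives C4=C5, frees O6, and leaves the other oxirane as a vinyl epoxide whose allylic carbon C3 can be inverted by acetate.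

## Logic of the disconnections

19 ⇒ 18. The O6–Si bond is introduced retrosynthetically. With O6 masked until the end, benzoylation of O7 competes only with a tertiary hydroxyl. The forward step must remove silicon without creating an alkoxide at O6, because that alkoxide is 1,3 to both the O7 benzoate and the O2 acetate.

18 ⇒ 16 + 17. The acyl–oxygen bond at O7 is cut. This takes the aromatic ester out and leaves a primary/tertiary diol, so site selectivity is not in question. The forward acylation needs a weak base and low temperature so that the O2 acetate stays in place.

16 ⇒ 15. The two acetal C–O bonds (O1–CMe2 and O7–CMe2) are re-formed. One small protecting group then serves O1 and O7 from the meso stage onwards. The forward hydrolysis has to spare two acetates and a silyl ether.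

15 ⇒ 13. The C3–O bond to acetate and the acetyl–O2 bond are cut, and O2 is reconnected to C3 as an oxirane. C3 is the only trans centre, so it is the one to make with inversion; both acetates and the only non-cis relationship disappear in one retrosynthetic step. The forward opening must take place at allylic C3 by backside attack, not at C2 and not in conjugate fashion at C5.

13 ⇒ 12. The O6–Si bond is cut. This is protecting-group bookkeeping only: O6 must be distinguishable from O2 when the acetates are put on. The forward silylation must not use a Lewis acid that would open the vinyl epoxide.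

12 ⇒ 10 (key disconnection). The C4=C5 π bond is removed, O6 is reconnected to C5 and a hydrogen is returned to C4. The molecule becomes meso, with no absolute configuration left to control and all ring C–O bonds accounted for. The forward step must choose one of two enantiotopic oxiranes; checked against 19, 10 has both oxiranes cis to O1 and 12 has the 6S configuration, as required.

10 ⇒ 8 + 9. The two acetal bonds are cut. 10 is achiral, so any isomer with a trans oxirane (chiral, racemic) can be removed before the chiral reagent is spent. The acetal is the right group for the key step: inert to lithium amides, small on the oxygen-bearing face, and lying in the mirror plane.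

8 ⇒ 7. The two C7–H bonds are removed, returning C7 to the ester level. The ester is deliberately kept through the epoxidation; reducing first would give a diol that is an arene hydrate of benzyl alcohol, prone to aromatise, with a homoallylic O7 hydroxyl able to direct oxygen to the wrong face. The forward reduction must leave two oxiranes untouched.

7 ⇒ 5. The four oxirane C–O bonds are cut. This leads back to a flat diene with a single oxygenated sp3 carbon. The forward step must deliver both oxygens to the face of the C1 hydroxyl.

5 ⇒ 3. The C1–O bond is cut. The forward enolate oxidation must take place at C1 and not at C3/C5 of the dienolate, and must not aromatise the ring.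

3 ⇒ 2 ⇒ 1. The ester O–CH3 bond is cut, then the C1–H and C4–H bonds, returning to the arene. All seven skeletal carbons come from 1; the forward reduction must stop at the unconjugated 2,5-diene.

## Other disconnections considered

**Alternative 1:** The cut is through the two C–O bonds of a C5–C6 oxirane in the epoxy enone A1. This leads back to the achiral p-quinol A2 and from there to 4-hydroxybenzyl alcohol A3 (benzoylation of the benzylic hydroxyl, then oxidative dearomatisation of the phenol in water). The forward key step would be nucleophilic epoxidation of one of the two enantiotopic enone double bonds of A2 with tBuOOH under a La(OiPr)3–binaphthol catalyst, the tertiary hydroxyl sitting on lanthanum so that the peroxide arrives syn to it.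
- In its favour: it reads the same mirror plane through C1 and C4, breaks it catalytically instead of with a stoichiometric chiral base, reaches the desymmetrised ring in about three steps, and carries the C7 benzoate from the start. On these three points it is the better plan. The C4 ketone also invites a Wharton transposition, which would place C4=C5 and the C6 hydroxyl exactly as in the target.
- Against it here: a cross-conjugated dienone is a reluctant acceptor for a lanthanide peroxide, and discrimination of the two alkenes of a p-quinol by this catalyst class would have to be developed. A second epoxidation would restore the mirror plane. The tertiary alkoxide next to CH2OBz invites a 1,2-benzoyl shift and retro-aldol loss of C7 under the basic conditions. After A1 only O6 of the three cis oxygens is in place, the remaining enone must still become the trans-diacetate with O2 cis to O1, and the hydrazine of a Wharton step endangers the benzoate.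
- Comparison: on structure the plans are equal in the symmetry they use, but 10 holds every cis relationship whereas A1 holds one. On mechanism, oxygen transfer to an alkene stands against proton removal with epoxide opening, both under reagent control. On step economy the alternative is shorter before its key step and longer and less selective after it; the total is expected to be similar, with more of its steps open.

**Alternative 2:** The cut is the C1–C7 bond. The tertiary alcohol A4 is traced to the C1 ketone A5, a protected cyclohexenone that a cyclitol of the chiral pool would supply. The forward key step would be 1,2-addition to A5 of the organocerium reagent made from the Grignard reagent A6 and CeCl3, followed later by Tamao–Fleming oxidation of the C–Si bond to the C7 hydroxyl.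
- In its favour: C2, C3 and C6 arrive with their final configurations, including the trans C2/C3 pair, and no enantioselective reaction has to be developed. On stereochemical security it is the better plan. The protecting groups (two p-methoxybenzyl ethers where the acetates go, a silyl ether on O6) are already sorted for the endgame. The nucleophile should enter anti to the two cis α-oxygens at C2 and C6, which is the face the target needs, and cerium limits enolisation.
- Against it here: A5 is an α,α′-dioxygenated β,γ-unsaturated ketone. C6–H is both α to the carbonyl and allylic (epimerisation, shift of the alkene into conjugation), and O3 is β to the carbonyl (elimination). Chelation by the α-alkoxy groups could reverse the facial preference. The silyl oxidation needs fluoride and peroxide beside a silyl ether and an alkene. Making A5 from a cyclitol costs many protection and deoxygenation steps.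
- Comparison: on structure, this plan buys six oxygenated ring carbons and removes oxygens, whereas the chosen plan starts from a bare arene and adds exactly the oxygens needed; C7 is a separate C–C bond formation here and the carboxyl carbon of 1 there. On mechanism, a substrate-controlled carbonyl addition is at least as predictable as the chiral-base step. On step economy the alternative is clearly longer; the count to A5 alone is expected to exceed the whole chosen route.

**Alternative 3:** The cut is the ring bond C3–C4. The cyclohexenol A7 is opened to the acyclic aldehyde A8, which carries a Z-iodoalkene at C4 and would be built from a branched pentose. The forward key step would be an intramolecular Nozaki–Hiyama–Kishi reaction: CrCl2 with catalytic NiCl2 converts the carbon–iodine bond into a vinylchromium species (zerovalent nickel inserts, trivalent chromium takes over the vinyl group), which adds to the C3 aldehyde in a 6-exo-trig closure.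
- In its favour: C1, C2 and C6 come from the sugar, and the reaction tolerates the benzoate, the silyl ether and the acetonide. The protecting-group pattern of A7 is better than that of the chosen route: its acetonide spans exactly O1 and O6, the two hydroxyls left free in the target, and the benzoate is already on O7. The endgame would be three steps (free O2, acetylate O2 and O3, remove the acetonide).
- Against it here: the new C3 carbinol must form trans to O2, and its control in such closures is uncertain, so a correction by oxidation–reduction or inversion may be needed. A8 needs a quaternary branched sugar carbon, a Z-selective iodo-olefination and a configurationally labile α-silyloxy aldehyde. Several equivalents of a toxic divalent chromium salt and high dilution are required.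
- Comparison: on structure, the ring is made here, whereas the chosen plan takes it ready-made from 1. On mechanism, C3 is set here by a diastereoselective addition of uncertain sense and there by an SN2 inversion whose outcome is fixed by mechanism. On step economy the alternative is longer before its key step and shorter after it, and is expected to be longer in total.

Key step: step 7

Assumption on the chemistry: the sense of induction of the proline-derived lithium amide on 10 is taken to parallel its behaviour with cyclohexene oxide, for which the (R)-amide leads to the carbinol geometry that corresponds to 6S in 12; should the sense prove opposite, the (S)-amine is used and nothing else changes.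

## Route

Step 1
Reactants: 1 benzoic acid
Product: 2 cyclohexa-2,5-diene-1-carboxylic acid
Conditions: Na, NH3 (l), EtOH, −78 → −33 °C; NH4Cl; aq. HCl
Reagents that add atoms: none
Why: Birch reduction; the carboxylate stabilises negative charge at the ipso and para carbons, so protonation there gives the unconjugated 1,4-dihydro acid with C1 and C4 as the only sp3 ring carbons.

Step 2
Reactants: 2 cyclohexa-2,5-diene-1-carboxylic acid
Product: 3 methyl cyclohexa-2,5-diene-1-carboxylate
Conditions: MeOH, H2SO4 (cat.), 40 °C
Reagents that add atoms: methanol, CO
Why: Fischer esterification; acidic conditions avoid the base-induced shift of the skipped diene into conjugation, and the ester provides an enolisable C1–H for the next step.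

Step 3
Reactants: 3 methyl cyclohexa-2,5-diene-1-carboxylate
Product: 5 methyl 1-hydroxycyclohexa-2,5-diene-1-carboxylate, via potassium dienolate 4 (not isolated)
Conditions: KN(SiMe3)2, THF, −78 °C; then 3-phenyl-2-(phenylsulfonyl)oxaziridine, −78 °C; aq. NH4Cl
Reagents that add atoms: 3-phenyl-2-(phenylsulfonyl)oxaziridine, O=S(=O)(c1ccccc1)N1OC1c1ccccc1
Why: Electrophilic hydroxylation of an ester enolate by an N-sulfonyloxaziridine; the cross-conjugated dienolate reacts at C1, as in Birch reductive alkylations, which keeps the 2,5-diene. C1 lies on the mirror plane, so no stereocentre arises, and the geminal ester makes the bis-allylic tertiary alcohol resistant to ionisation and loss of water.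

Step 4
Reactants: 5 methyl 1-hydroxycyclohexa-2,5-diene-1-carboxylate
Product: 7 meso methyl 2,3:5,6-diepoxy-1-hydroxycyclohexane-1-carboxylate (both oxirane oxygens cis to the hydroxyl), via racemic cis-monoepoxide 6 (not isolated)
Conditions: VO(acac)2 (cat.), tBuOOH (anhydrous, in decane), PhMe, 40 °C
Reagents that add atoms: tert-butyl hydroperoxide, CC(C)(C)OO
Why: Hydroxyl-directed epoxidation of an allylic alcohol by a pentavalent vanadium alkylperoxide; the C1 hydroxyl is allylic to both alkenes and, bound to vanadium, delivers oxygen to its own face twice, which sets C2, C3, C5 and C6 all cis to O1 (substrate control). With C7 still an ester there is no second hydroxyl that could direct to the other face.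

Step 5
Reactants: 7 meso methyl 2,3:5,6-diepoxy-1-hydroxycyclohexane-1-carboxylate
Product: 8 meso 2,3:5,6-diepoxy-1-(hydroxymethyl)cyclohexan-1-ol (O1 and both oxirane oxygens cis)
Conditions: NaBH4, MeOH–THF, 0 °C → rt
Reagents that add atoms: none
Why: Borohydride reduction of an α-hydroxy ester, activated by the neighbouring hydroxyl and the electron-poor α-carbon; oxiranes are not opened by NaBH4 under these conditions. The cis relation of O1 to both oxiranes rules out a Payne-type migration because no backside trajectory exists.

Step 6
Reactants: 8 meso 2,3:5,6-diepoxy-1-(hydroxymethyl)cyclohexan-1-ol; 9 2,2-dimethoxypropane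
Product: 10 meso 2,3:5,6-diepoxy-1,7-O-isopropylidene-1-(hydroxymethyl)cyclohexan-1-ol (spiro acetonide on O1/O7, both oxiranes cis to O1)
Conditions: Me2C(OMe)2, PPTS (cat.), acetone, rt
Reagents that add atoms: 2,2-dimethoxypropane, COC(C)(C)OC
Why: Acid-catalysed transacetalisation; the primary O7 forms the mixed acetal and the tertiary O1 closes the five-membered dioxolane. The weak acid spares the oxiranes, and the new ring lies in the mirror plane, so 10 stays meso.

Step 7
Reactants: 10 meso 2,3:5,6-diepoxy-1,7-O-isopropylidene-1-(hydroxymethyl)cyclohexan-1-ol
Product: 12 (1S,2R,3R,6S)-2,3-epoxy-1,7-O-isopropylidene-1-(hydroxymethyl)cyclohex-4-ene-1,6-diol (oxirane and C6 hydroxyl both cis to O1), via lithium alkoxide 11 (not isolated)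
Conditions: (R)-2-(pyrrolidin-1-ylmethyl)pyrrolidine (1.6 equiv), n-BuLi (1.5 equiv), THF, 0 °C; add 10, 0 °C → rt; aq. NH4Cl
Reagents that add atoms: none
Why: The lithium amide, internally chelated by its pyrrolidine nitrogen, binds one oxirane oxygen, and its amide nitrogen takes the C4 hydrogen on the same face through a cyclic six-centre syn-β-elimination, so C5–O breaks as C4=C5 forms and O6 remains as the lithium alkoxide 11. The closest known reaction type is the enantioselective rearrangement of meso cyclohexene oxides to cyclohex-2-enols by chiral lithium amides, applied here to a meso bis-epoxide. No ring is closed and no C–C σ bond is made; the step creates the C4=C5 π bond and cuts one C–O bond. No new sp3 centre is generated: the molecule becomes chiral because the mirror plane is lost, and which half reacts is decided by the chiral amide (reagent control), while the all-cis relative configuration is inherited from 10. The step needs enantiotopic-group selectivity, and the substrate narrows the choice: C4 carries the only β-hydrogens (C1 is quaternary), only one of them is syn to the oxiranes, and it is shared by both, so the base has a clean two-way choice. Further rearrangement is blocked because after the first elimination C4 is sp2 and the remaining oxirane has no β-hydrogen. The acetonide is inert to the base, lies in the mirror plane and leaves the oxygen-bearing face at C4 open.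

Step 8
Reactants: 12 (1S,2R,3R,6S)-2,3-epoxy-1,7-O-isopropylidene-1-(hydroxymethyl)cyclohex-4-ene-1,6-diol
Product: 13 (1R,2R,3R,6S)-6-O-tert-butyldimethylsilyl ether of 12 (the C1 descriptor changes by priority only)
Conditions: TBSCl, imidazole, DMAP (cat.), DMF, rt → 40 °C
Reagents that add atoms: tert-butyldimethylsilyl chloride, CC(C)(C)[Si](C)(C)Cl
Why: Silylation of the secondary allylic hydroxyl under basic, Lewis-acid-free conditions that leave the vinyl oxirane intact; the silyl ether keeps O6 out of the later acetylation.

Step 9
Reactants: 13 (1R,2R,3R,6S)-6-O-tert-butyldimethylsilyl ether of 12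
Product: 15 (1R,2R,3S,6S)-2,3-diacetoxy-6-(tert-butyldimethylsilyloxy)-1,7-O-isopropylidene-1-(hydroxymethyl)cyclohex-4-en-1-ol (O2 cis and O3 trans to O1), via hydroxy acetate 14 (not isolated)
Conditions: AcOH, NaOAc, 50 °C; evaporate; then Ac2O, pyridine, DMAP (cat.), rt
Reagents that add atoms: acetic acid, CC(=O)O; acetic anhydride, CC(=O)OC(C)=O
Why: Acetolysis of a vinyl epoxide: acetate attacks the activated allylic C3 anti to the departing oxygen (SN2-type, inversion), while C2 is shut off by the adjacent quaternary C1; this sets the 2,3-trans pair, C3 going from R to S. The freed C2 hydroxyl of 14 is then esterified in the same flask by DMAP-catalysed acylation.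

Step 10
Reactants: 15 (1R,2R,3S,6S)-2,3-diacetoxy-6-(tert-butyldimethylsilyloxy)-1,7-O-isopropylidene-1-(hydroxymethyl)cyclohex-4-en-1-ol
Product: 16 (1R,2R,3S,6S)-2,3-diacetoxy-6-(tert-butyldimethylsilyloxy)-1-(hydroxymethyl)cyclohex-4-en-1-ol
Conditions: AcOH–H2O (4:1), 50 °C
Reagents that add atoms: none
Why: Acid hydrolysis of the dioxolane; the acetates and the hindered secondary silyl ether should be stable to aqueous acetic acid, and acyl shifts are slow at this acidity.

Step 11
Reactants: 16 (1R,2R,3S,6S)-2,3-diacetoxy-6-(tert-butyldimethylsilyloxy)-1-(hydroxymethyl)cyclohex-4-en-1-ol; 17 benzoyl chloride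
Product: 18 [(1R,2R,3S,6S)-2,3-diacetoxy-6-(tert-butyldimethylsilyloxy)-1-hydroxycyclohex-4-en-1-yl]methyl benzoate
Conditions: BzCl, pyridine, CH2Cl2, 0 °C
Reagents that add atoms: benzoyl chloride, O=C(Cl)c1ccccc1
Why: Pyridine-mediated acylation of the only primary hydroxyl; the tertiary C1 hydroxyl does not react at 0 °C and O6 is still silylated, so the site of benzoylation is unambiguous.

Step 12
Reactants: 18 [(1R,2R,3S,6S)-2,3-diacetoxy-6-(tert-butyldimethylsilyloxy)-1-hydroxycyclohex-4-en-1-yl]methyl benzoate
Product: 19 [(1S,2R,3S,6S)-2,3-diacetoxy-1,6-dihydroxycyclohex-4-en-1-yl]methyl benzoate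
Conditions: HF·pyridine, pyridine, THF, 0 °C → rt
Reagents that add atoms: none
Why: Fluoride cleavage of the silyl ether under buffered, slightly acidic conditions; no free alkoxide forms at O6, which avoids benzoyl or acetyl shifts from O7 or O2, and the allylic esters are untouched.

## Compound list

1 | benzoic acid | O=C(O)c1ccccc1 | starting material
2 | cyclohexa-2,5-diene-1-carboxylic acid | O=C(O)C1C=CCC=C1 | intermediate
3 | methyl cyclohexa-2,5-diene-1-carboxylate | COC(=O)C1C=CCC=C1 | intermediate
4 | potassium dienolate of 3 (potassium (cyclohexa-2,5-dien-1-ylidene)(methoxy)methanolate) | [K+].[O-]C(OC)=C1C=CCC=C1 | intermediate (not isolated)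
5 | methyl 1-hydroxycyclohexa-2,5-diene-1-carboxylate | COC(=O)C1(O)C=CCC=C1 | intermediate
6 | racemic methyl 2,3-epoxy-1-hydroxycyclohex-5-ene-1-carboxylate, oxirane cis to the hydroxyl (one enantiomer drawn) | O1[C@@H]2CC=C[C@](C(=O)OC)(O)[C@H]12 | intermediate (not isolated)
7 | meso methyl (2R,3R,5S,6S)-2,3:5,6-diepoxy-1-hydroxycyclohexane-1-carboxylate, both oxiranes cis to the hydroxyl | O1[C@@H]2C[C@@H]3O[C@@H]3[C@](C(=O)OC)(O)[C@H]12 | intermediate
8 | meso (2R,3R,5S,6S)-2,3:5,6-diepoxy-1-(hydroxymethyl)cyclohexan-1-ol, all ring oxygens cis | O1[C@@H]2C[C@@H]3O[C@@H]3[C@](CO)(O)[C@H]12 | intermediate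
9 | 2,2-dimethoxypropane | COC(C)(C)OC | starting material
10 | meso (2R,3R,5S,6S)-2,3:5,6-diepoxy-1,7-O-isopropylidene-1-(hydroxymethyl)cyclohexan-1-ol (spiro acetonide, all ring oxygens cis) | O1[C@@H]2C[C@@H]3O[C@@H]3[C@]4(OC(C)(C)OC4)[C@H]12 | intermediate
11 | lithium alkoxide of 12 | O1[C@@H]2C=C[C@H]([O-])[C@]3(OC(C)(C)OC3)[C@H]12.[Li+] | intermediate (not isolated)
12 | (1S,2R,3R,6S)-2,3-epoxy-1,7-O-isopropylidene-1-(hydroxymethyl)cyclohex-4-ene-1,6-diol | O1[C@@H]2C=C[C@H](O)[C@]3(OC(C)(C)OC3)[C@H]12 | intermediate
13 | (1R,2R,3R,6S)-6-O-tert-butyldimethylsilyl ether of 12 | O1[C@@H]2C=C[C@H](O[Si](C)(C)C(C)(C)C)[C@]3(OC(C)(C)OC3)[C@H]12 | intermediate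
14 | (1R,2R,3S,6S)-3-acetoxy-6-(tert-butyldimethylsilyloxy)-1,7-O-isopropylidene-1-(hydroxymethyl)cyclohex-4-ene-1,2-diol (C2–OH cis, C3–OAc trans to O1) | CC(=O)O[C@H]1C=C[C@H](O[Si](C)(C)C(C)(C)C)[C@]2(OC(C)(C)OC2)[C@@H]1O | intermediate (not isolated)
15 | (1R,2R,3S,6S)-2,3-diacetoxy-6-(tert-butyldimethylsilyloxy)-1,7-O-isopropylidene-1-(hydroxymethyl)cyclohex-4-en-1-ol | CC(=O)O[C@H]1C=C[C@H](O[Si](C)(C)C(C)(C)C)[C@]2(OC(C)(C)OC2)[C@@H]1OC(C)=O | intermediate
16 | (1R,2R,3S,6S)-2,3-diacetoxy-6-(tert-butyldimethylsilyloxy)-1-(hydroxymethyl)cyclohex-4-en-1-ol | CC(=O)O[C@H]1C=C[C@H](O[Si](C)(C)C(C)(C)C)[C@@](O)(CO)[C@@H]1OC(C)=O | intermediate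
17 | benzoyl chloride | O=C(Cl)c1ccccc1 | starting material
18 | [(1R,2R,3S,6S)-2,3-diacetoxy-6-(tert-butyldimethylsilyloxy)-1-hydroxycyclohex-4-en-1-yl]methyl benzoate | CC(=O)O[C@H]1C=C[C@H](O[Si](C)(C)C(C)(C)C)[C@@](O)(COC(=O)c2ccccc2)[C@@H]1OC(C)=O | intermediate
19 | [(1S,2R,3S,6S)-2,3-diacetoxy-1,6-dihydroxycyclohex-4-en-1-yl]methyl benzoate | CC(=O)O[C@H]1C=C[C@H](O)[C@@](O)(COC(=O)c2ccccc2)[C@@H]1OC(C)=O | target

## Step count and least certain steps

Total step count: 12. Longest linear sequence: 12 steps (1 → 19); 9 and 17 are bought and enter in steps 6 and 11.

**Step 7 (key step).** What may go wrong: weak discrimination between the two enantiotopic oxiranes, because the three cis oxygens of 10 can hold lithium in a symmetric, unproductive chelate that competes with the ordered amide–oxirane complex. In addition, excess base may lithiate the vinyl oxirane of 11 at C3 and open it to an enone, and the sense of induction rests on analogy only. Fallback: setting out from 10, rearrangement with the achiral base LiN(iPr)2 (THF, 0 °C) gives 12 together with its enantiomer F1. Esterification of the mixture with (S)-naproxen (DCC, DMAP, CH2Cl2, 0 °C) gives two diastereomers, the (S)-naproxen ester of 12 F2 and the (S)-naproxen ester of the enantiomer F3, which are separated by chromatography or crystallisation. K2CO3 in MeOH releases 12 from F2, where the route is rejoined.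

**Step 4.** What may go wrong: slow or incomplete second epoxidation and erosion of facial selectivity, because each alkene is deactivated by the geminal ester and hydroxyl at C1 and the hindered tertiary hydroxyl binds vanadium less readily; prolonged warming with the peroxide also risks dehydration of the dienol towards an arene. Fallback: setting out from 5, LiAlH4 (Et2O, 0 °C, basic work-up) gives 1-(hydroxymethyl)cyclohexa-2,5-dien-1-ol F4, whose primary hydroxyl is silylated (TBSCl, imidazole, CH2Cl2, 0 °C) to give the silyl ether F5. Its electron-richer alkenes, now with a single free hydroxyl, are epoxidised (VO(acac)2, tBuOOH, PhMe, rt) to the all-cis diepoxide F6, and Bu4NF in THF removes the silyl group to return to the route at 8.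

**Step 9.** What may go wrong: loss of regio- and stereocontrol in the oxirane opening, by conjugate attack at C5 or by ionisation to an allyl cation and collapse with retention at C3, together with slow cleavage of the silyl ether in warm acetic acid. Fallback: setting out from 13, hydroxide opening under basic conditions (KOH, DMSO–H2O, 70 °C), where no cation can form, gives the 2,3-trans diol F7. Acetylation of both hydroxyls (Ac2O, pyridine, DMAP) returns to the route at 15.

**Step 3.** What may go wrong: single-electron oxidation of the electron-rich dienolate with aromatisation to the benzoate, and addition of the enolate to the sulfonylimine left behind by the oxidant. Fallback: setting out from 3, LiN(iPr)2 and then Me3SiCl (THF, −78 °C) give the silyl ketene acetal F8. This is oxidised with dimethyldioxirane in acetone at −78 °C (Rubottom oxidation) to the α-silyloxy ester F9, and brief treatment with citric acid in MeOH returns to the route at 5.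

**Step 10.** What may go wrong: sluggish hydrolysis of the hindered spiro-dioxolane, so that stronger acid becomes necessary and premature loss of the silyl ether or an O2→O7 acetyl shift sets in. Fallback: setting out from 15, both protecting groups are removed on purpose with aqueous HF in MeCN to give the triol diacetate F10. Its primary hydroxyl alone is then benzoylated (17, 2,4,6-collidine, CH2Cl2, −40 °C), which comes back to the route at 19 and bypasses 16 and 18.

## Further compounds

F1 | step 7 | (1R,2S,3S,6R)-2,3-epoxy-1,7-O-isopropylidene-1-(hydroxymethyl)cyclohex-4-ene-1,6-diol (enantiomer of 12) | O1[C@H]2C=C[C@@H](O)[C@@]3(OC(C)(C)OC3)[C@@H]12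
F2 | step 7 | (S)-2-(6-methoxynaphthalen-2-yl)propanoate ester of 12 at O6 | O1[C@@H]2C=C[C@H](OC(=O)[C@@H](C)c3ccc4cc(OC)ccc4c3)[C@]5(OC(C)(C)OC5)[C@H]12
F3 | step 7 | (S)-2-(6-methoxynaphthalen-2-yl)propanoate ester of F1 at O6 | O1[C@H]2C=C[C@@H](OC(=O)[C@@H](C)c3ccc4cc(OC)ccc4c3)[C@@]5(OC(C)(C)OC5)[C@@H]12
F4 | step 4 | 1-(hydroxymethyl)cyclohexa-2,5-dien-1-ol | OCC1(O)C=CCC=C1
F5 | step 4 | 1-[(tert-butyldimethylsilyloxy)methyl]cyclohexa-2,5-dien-1-ol | CC(C)(C)[Si](C)(C)OCC1(O)C=CCC=C1
F6 | step 4 | meso 1-[(tert-butyldimethylsilyloxy)methyl]-2,3:5,6-diepoxycyclohexan-1-ol, both oxiranes cis to the hydroxyl | O1[C@@H]2C[C@@H]3O[C@@H]3[C@](CO[Si](C)(C)C(C)(C)C)(O)[C@H]12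
F7 | step 9 | (1R,2R,3S,6S)-6-(tert-butyldimethylsilyloxy)-1,7-O-isopropylidene-1-(hydroxymethyl)cyclohex-4-ene-1,2,3-triol (C2–OH cis, C3–OH trans to O1) | O[C@H]1C=C[C@H](O[Si](C)(C)C(C)(C)C)[C@]2(OC(C)(C)OC2)[C@@H]1O
F8 | step 3 | [(cyclohexa-2,5-dien-1-ylidene)(methoxy)methoxy]trimethylsilane (silyl ketene acetal of 3) | COC(O[Si](C)(C)C)=C1C=CCC=C1
F9 | step 3 | methyl 1-(trimethylsilyloxy)cyclohexa-2,5-diene-1-carboxylate | COC(=O)C1(O[Si](C)(C)C)C=CCC=C1
F10 | step 10 | (1S,2R,3S,6S)-2,3-diacetoxy-1-(hydroxymethyl)cyclohex-4-ene-1,6-diol | CC(=O)O[C@H]1C=C[C@H](O)[C@@](O)(CO)[C@@H]1OC(C)=O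
A1 | alternative 1 | 5,6-epoxy-4-hydroxy-4-(benzoyloxymethyl)cyclohex-2-enone, oxirane cis to the hydroxyl | O=C1C=C[C@](O)(COC(=O)c2ccccc2)[C@H]3O[C@@H]13
A2 | alternative 1 | 4-hydroxy-4-(benzoyloxymethyl)cyclohexa-2,5-dienone | O=C1C=CC(O)(COC(=O)c2ccccc2)C=C1
A3 | alternative 1 | 4-hydroxybenzyl alcohol | OCc1ccc(O)cc1
A4 | alternative 2 | C1 tertiary alcohol with (isopropoxydimethylsilyl)methyl group, O2 and O3 as p-methoxybenzyl ethers, O6 as tert-butyldimethylsilyl ether | COc1ccc(CO[C@H]2C=C[C@H](O[Si](C)(C)C(C)(C)C)[C@@](O)(C[Si](C)(C)OC(C)C)[C@@H]2OCc2ccc(OC)cc2)cc1
A5 | alternative 2 | C1 ketone precursor of A4 | COc1ccc(CO[C@H]2C=C[C@H](O[Si](C)(C)C(C)(C)C)C(=O)[C@@H]2OCc2ccc(OC)cc2)cc1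
A6 | alternative 2 | (isopropoxydimethylsilyl)methylmagnesium chloride | CC(C)O[Si](C)(C)C[Mg]Cl
A7 | alternative 3 | C3 allylic alcohol of the protected cyclohexene (O1/O6 acetonide, O2 silyl ether, O7 benzoate) | O[C@H]1C=C[C@@H]2OC(C)(C)O[C@]2(COC(=O)c3ccccc3)[C@@H]1O[Si](C)(C)C(C)(C)C
A8 | alternative 3 | acyclic C3 aldehyde with Z-iodoalkene at C4, precursor of A7 | I/C=C\[C@@H]1OC(C)(C)O[C@]1(COC(=O)c2ccccc2)[C@@H](C=O)O[Si](C)(C)C(C)(C)C
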